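Everything rests on cutting the pyranone ring of coumarin A (O1, C2, C3, C4) away from its benzene ring. O1 (on C8a) and C4 (on C4a) are ortho neighbours, and the flanking C5–H and C8–H cannot bias an aryne, so a mirror-symmetric 4,5-methylenedioxybenzyne is chosen. In one operation it draws O1 and C4 from a single dimethylformamide molecule. An ester enolate captures the resulting amino ortho-quinone methide at C4, and lactonisation with amine loss closes the ring. The precursors are a sesamol-derived ortho-silylaryl triflate and a silyl ketene acetal that already carries coumarin B on the future C3 oxygen. Acetal cleavage and acidity-guided O7-methylation finish the synthesis.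

Key step: step 6

Remark on the chemistry (assumption): the ketene acetal is drawn as the Z isomer expected from a chelated lithium enolate. Either isomer would serve, because C3 ends as an sp2 carbon.

Design points:
- Coumarin A is numbered O1, C2, C3, C4, C4a, C5 to C8, C8a. Coumarin B is the umbelliferone unit.
- The ketene acetal is made by in situ silyl trapping, so no free enolate lingers next to coumarin B.
- It keeps the fluoride-labile Me3Si group so that the enolate is released at once.
- It is the limiting component in the key step.
- It is added only after the silylaryl triflate has been consumed in dilute dimethylformamide.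

Step 1
Reactants: 1 sesamol (1,3-benzodioxol-5-ol)
Product: 2 6-bromo-1,3-benzodioxol-5-ol
Conditions: NBS (1.0 equiv), MeCN, 0 °C
Reagents that add atoms: N-bromosuccinimide, O=C1CCC(=O)N1Br
Why: Electrophilic aromatic bromination goes to C6, which is ortho to the hydroxyl and para to a dioxole oxygen, whereas the other ortho position C4 is wedged between two oxygen-bearing carbons.

Step 2
Reactants: 2 6-bromo-1,3-benzodioxol-5-ol
Product: 3 [(6-bromo-1,3-benzodioxol-5-yl)oxy]trimethylsilane
Conditions: (Me3Si)2NH (1.0 equiv), THF, 70 °C; evaporate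
Reagents that add atoms: hexamethyldisilazane, C[Si](C)(C)N[Si](C)(C)C
Why: Phenol O-silylation with a silazane is driven by loss of ammonia and leaves no salt, so evaporation should give material dry enough for the lithiation.

Step 3
Reactants: 3 [(6-bromo-1,3-benzodioxol-5-yl)oxy]trimethylsilane
Product: 6 6-(trimethylsilyl)-1,3-benzodioxol-5-yl trifluoromethanesulfonate, via aryllithium 4 (not isolated), via lithium phenoxide 5 (not isolated)
Conditions: n-BuLi (1.1 equiv), THF, −78 °C; then Tf2O (1.2 equiv), −78 °C; cold aq. NaHCO3
Reagents that add atoms: trifluoromethanesulfonic anhydride, O=S(=O)(OS(=O)(=O)C(F)(F)F)C(F)(F)F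
Why: Bromine–lithium exchange gives 4, whose carbanion takes the silyl group from the neighbouring oxygen (retro-Brook 1,3 O-to-C shift, driven by the change from aryl anion to phenoxide 5), and O-triflation of 5 in the same flask completes the standard entry to ortho-silylaryl triflates.

Step 4
Reactants: 7 umbelliferone (7-hydroxy-2H-chromen-2-one), 8 methyl bromoacetate
Product: 9 methyl [(2-oxo-2H-chromen-7-yl)oxy]acetate
Conditions: K2CO3 (1.5 equiv), acetone, reflux
Reagents that add atoms: methyl bromoacetate (8), COC(=O)CBr
Why: Williamson ether synthesis, in which K2CO3 fully ionises the acidic 7-hydroxyl and the primary alpha-bromo ester is an excellent SN2 partner, under conditions that leave the lactone closed.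

Step 5
Reactants: 9 methyl [(2-oxo-2H-chromen-7-yl)oxy]acetate
Product: 11 7-{[(Z)-2-methoxy-2-(trimethylsilyloxy)ethenyl]oxy}-2H-chromen-2-one, via lithium enolate 10 (not isolated)
Conditions: Me3SiCl (3 equiv), then LiN(SiMe3)2 (1.15 equiv) dropwise, THF, −78 °C to 0 °C; evaporate, dry toluene, filter under Ar; used at once
Reagents that add atoms: chlorotrimethylsilane, C[Si](C)(C)Cl
Why: Kinetic ester enolisation with in situ silyl trapping (the silyl ketene acetal formation used in Ireland–Claisen chemistry), in which the hindered amide removes the OCH2 proton acidified by ester and aryloxy group, and the Me3SiCl already present captures chelated enolate 10 on oxygen before it can add to C4 of coumarin B or to a second ester.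

Step 6
Reactants: 6 6-(trimethylsilyl)-1,3-benzodioxol-5-yl trifluoromethanesulfonate, 11 7-{[(Z)-2-methoxy-2-(trimethylsilyloxy)ethenyl]oxy}-2H-chromen-2-one, 12 dimethylformamide
Product: 19 7-[(2-oxo-2H-chromen-7-yl)oxy]-6H-[1,3]dioxolo[4,5-g]chromen-6-one, via benzyne 13 (not isolated), via benzoxete 14 (not isolated), via ortho-quinone methide 15 (not isolated), via caesium enolate 16 (not isolated), via Mannich adduct 17 (not isolated), via aminodihydrocoumarin 18 (not isolated)
Conditions: 6 (1.5 equiv), CsF (5 equiv, flame-dried), dry 12 as solvent (0.03 M in 6), 4 Å MS, 25 °C until 6 is consumed; then 11 (1.0 equiv) in 12, 0 °C to 25 °C, then 60 °C; 1 M HCl work-up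
Reagents that add atoms: dimethylformamide (12), CN(C)C=O
Why: Proposed new method: fluoride-induced 1,2-elimination of 6 gives benzyne 13, whose strained triple bond takes up the C=O of solvent 12 in a stepwise [2+2] to benzoxete 14 (O1–C8a and C4–C4a), and ring opening gives ortho-quinone methide 15, a push-pull vinylogous amide (iminium phenoxide in its dipolar form) that should persist for a while in the dry medium. Residual fluoride then strips the silyl group from 11, enolate 16 adds through carbon to the iminium-like C4 of 15 in a Mannich-type step (C3–C4), the phenoxide of 17 closes the pyranone ring by 6-exo-trig acyl substitution at the ester carbon (O1–C2), and retro-aza-Michael (E1cB) loss of dimethylamine from 18 is driven by formation of the conjugated coumarin. The closest known reaction type is the three-component coumarin synthesis from arynes, formamides and doubly activated methylene compounds such as malonates, and what is new is a singly activated 2-aryloxy ester enolate stored as a silyl ketene acetal. The C3 and C4 stereocentres of 17 and 18 need no control because both become sp2. Regioselectivity does not arise, since the mirror plane of 13 makes its two aryne carbons equivalent and a single benzoxete results. Chemoselectivity rests on timing and concentration, because 13 is generated dilute in neat 12 and is gone before 11 arrives, so neither [2+2] of the ketene acetal nor arylation of the enolate can compete, and C4 of 15 is a far better acceptor than C4 of coumarin B.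

Step 7
Reactants: 19 7-[(2-oxo-2H-chromen-7-yl)oxy]-6H-[1,3]dioxolo[4,5-g]chromen-6-one
Product: 21 6,7-dihydroxy-3-[(2-oxo-2H-chromen-7-yl)oxy]-2H-chromen-2-one, via chloromethyl ether borate 20 (not isolated)
Conditions: BCl3 (4 equiv, 1 M in CH2Cl2), CH2Cl2, 0 °C to 25 °C; then 1 M HCl/THF, 25 °C
Reagents that add atoms: none
Why: Lewis-acid cleavage of an aryl methylene acetal, in which BCl3 binds the more basic O6, chloride opens the O6–CH2 bond to 20 and aqueous acid hydrolyses the chloromethyl ether and the borate, while the diaryl ether and both lactones offer no alkyl C–O bond to break and only complex reversibly.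

Step 8
Reactants: 21 6,7-dihydroxy-3-[(2-oxo-2H-chromen-7-yl)oxy]-2H-chromen-2-one
Product: 22 6-hydroxy-7-methoxy-3-[(2-oxo-2H-chromen-7-yl)oxy]-2H-chromen-2-one (target)
Conditions: Li2CO3 (1.2 equiv), MeI (1.2 equiv), DMF, 45 °C, Ar
Reagents that add atoms: iodomethane, CI
Why: Acidity-controlled phenol O-alkylation (SN2), in which the C7 hydroxyl is para to C4a and conjugated through C4=C3 with the lactone carbonyl, so the weak, sparingly soluble base ionises it in preference to the C6 hydroxyl and only O7 is methylated.

Compound list

1 | sesamol (1,3-benzodioxol-5-ol) | Oc1ccc2OCOc2c1 | starting material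
2 | 6-bromo-1,3-benzodioxol-5-ol | Oc1cc2OCOc2cc1Br | intermediate
3 | [(6-bromo-1,3-benzodioxol-5-yl)oxy]trimethylsilane | C[Si](C)(C)Oc1cc2OCOc2cc1Br | intermediate
4 | {6-[(trimethylsilyl)oxy]-1,3-benzodioxol-5-yl}lithium | [Li]c1cc2OCOc2cc1O[Si](C)(C)C | intermediate (not isolated)
5 | lithium 6-(trimethylsilyl)-1,3-benzodioxol-5-olate | [Li+].[O-]c1cc2OCOc2cc1[Si](C)(C)C | intermediate (not isolated)
6 | 6-(trimethylsilyl)-1,3-benzodioxol-5-yl trifluoromethanesulfonate | C[Si](C)(C)c1cc2OCOc2cc1OS(=O)(=O)C(F)(F)F | intermediate
7 | umbelliferone (7-hydroxy-2H-chromen-2-one) | O=c1ccc2ccc(O)cc2o1 | starting material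
8 | methyl bromoacetate | COC(=O)CBr | starting material
9 | methyl [(2-oxo-2H-chromen-7-yl)oxy]acetate | COC(=O)COc1ccc2ccc(=O)oc2c1 | intermediate
10 | chelated lithium enolate of 9 (oxido group cis to the aryloxy group) | [Li+].CO/C([O-])=C/Oc1ccc2ccc(=O)oc2c1 | intermediate (not isolated)
11 | 7-{[(Z)-2-methoxy-2-(trimethylsilyloxy)ethenyl]oxy}-2H-chromen-2-one | CO/C(O[Si](C)(C)C)=C/Oc1ccc2ccc(=O)oc2c1 | intermediate
12 | dimethylformamide | CN(C)C=O | starting material
13 | 5,6-didehydro-1,3-benzodioxole (4,5-methylenedioxybenzyne) | C1=C2OCOC2=CC#C1 | intermediate (not isolated)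
14 | 2-(dimethylamino)-4,5-methylenedioxy-2H-benzoxete (racemic) | CN(C)C1Oc2cc3OCOc3cc12 | intermediate (not isolated)
15 | 6-[(dimethylamino)methylidene]-1,3-benzodioxol-5(6H)-one | CN(C)C=C1C=C2OCOC2=CC1=O | intermediate (not isolated)
16 | caesium enolate of 9 (geometry immaterial) | [Cs+].COC([O-])=COc1ccc2ccc(=O)oc2c1 | intermediate (not isolated)
17 | caesium 6-{1-(dimethylamino)-3-methoxy-3-oxo-2-[(2-oxo-2H-chromen-7-yl)oxy]propyl}-1,3-benzodioxol-5-olate (racemic diastereomer mixture, both centres lost later) | [Cs+].COC(=O)C(Oc1ccc2ccc(=O)oc2c1)C(N(C)C)c1cc2OCOc2cc1[O-] | intermediate (not isolated)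
18 | 8-(dimethylamino)-7-[(2-oxo-2H-chromen-7-yl)oxy]-7,8-dihydro-6H-[1,3]dioxolo[4,5-g]chromen-6-one (racemic diastereomer mixture, both centres lost later) | CN(C)C1C(Oc2ccc3ccc(=O)oc3c2)C(=O)Oc2cc3OCOc3cc12 | intermediate (not isolated)
19 | 7-[(2-oxo-2H-chromen-7-yl)oxy]-6H-[1,3]dioxolo[4,5-g]chromen-6-one | O=c1oc2cc3OCOc3cc2cc1Oc1ccc2ccc(=O)oc2c1 | intermediate
20 | 7-(chloromethoxy)-2-oxo-3-[(2-oxo-2H-chromen-7-yl)oxy]-2H-chromen-6-yl dichloroborinate | ClCOc1cc2oc(=O)c(Oc3ccc4ccc(=O)oc4c3)cc2cc1OB(Cl)Cl | intermediate (not isolated)
21 | 6,7-dihydroxy-3-[(2-oxo-2H-chromen-7-yl)oxy]-2H-chromen-2-one | Oc1cc2oc(=O)c(Oc3ccc4ccc(=O)oc4c3)cc2cc1O | intermediate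
22 | 6-hydroxy-7-methoxy-3-[(2-oxo-2H-chromen-7-yl)oxy]-2H-chromen-2-one | COc1cc2oc(=O)c(Oc3ccc4ccc(=O)oc4c3)cc2cc1O | target

Total step count: 8

Longest linear sequence: 6 (steps 1, 2, 3, 6, 7, 8)

Steps most likely to fail

1. Step 6.
- What may go wrong: the aryne–formamide adduct may decay before the enolate arrives, through capture of a second aryne at the phenoxide oxygen or hydrolysis by traces of water. The liberated enolate may also be lost to protonation or self-condensation.
- Fallback (known chemistry): it sets out from 1 and 9 and comes back at 19.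
- Sesamol 1 is ortho-formylated (MgCl2, Et3N, paraformaldehyde, MeCN, reflux; Casnati–Skattebøl conditions) at the unhindered C6 to give 6-hydroxy-1,3-benzodioxole-5-carbaldehyde F1.
- Ester 9 is saponified (LiOH, THF/H2O, then HCl to reclose any opened lactone) to [(2-oxo-2H-chromen-7-yl)oxy]acetic acid F2.
- Heating F1 and F2 in Ac2O with Et3N at about 120 °C (Perkin-type condensation of a salicylaldehyde with an aryloxyacetic acid) should give 19 directly.

2. Step 5.
- What may go wrong: conjugate addition or Claisen-type self-condensation of the enolate before it is silylated, competing C-silylation, and hydrolysis of the Me3Si ketene acetal during isolation.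
- Fallback: it sets out from 9 and comes back at 19. It replaces metal-enolate formation by soft enolisation and uses a silyl group that tolerates handling.
- Ester 9 is treated with t-BuMe2SiOTf and Et3N in CH2Cl2 at 0 °C to 25 °C. The ester is activated by O-silylation and deprotonated by the amine, so no free enolate ever exists.
- This gives 7-{[(Z)-2-(tert-butyldimethylsilyloxy)-2-methoxyethenyl]oxy}-2H-chromen-2-one F3 (Z drawn, either isomer serves), which can be washed and filtered through deactivated silica.
- F3 then takes the place of 11 in step 6.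

3. Step 8.
- What may go wrong: incomplete discrimination between the two phenols, and over-methylation.
- Fallback: it sets out from 21 and comes back at 22. It tells the two oxygens apart through their esters instead of their anions.
- Peracetylation (Ac2O, pyridine) gives 2-oxo-3-[(2-oxo-2H-chromen-7-yl)oxy]-2H-chromene-6,7-diyl diacetate F4.
- Thiolysis with PhSH and imidazole in N-methylpyrrolidone removes the C7 acetate, the ester of the better leaving phenoxide. This gives 7-hydroxy-2-oxo-3-[(2-oxo-2H-chromen-7-yl)oxy]-2H-chromen-6-yl acetate F5, which is also the thermodynamically preferred monoacetate, so any acyl migration works in the right direction.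
- Mitsunobu methylation (MeOH, PPh3, diisopropyl azodicarboxylate, THF) under neutral conditions gives 7-methoxy-2-oxo-3-[(2-oxo-2H-chromen-7-yl)oxy]-2H-chromen-6-yl acetate F6.
- Catalytic K2CO3 in MeOH followed by dilute HCl releases 22.

Further compounds

F1 | step 6 | 6-hydroxy-1,3-benzodioxole-5-carbaldehyde | O=Cc1cc2OCOc2cc1O
F2 | step 6 | [(2-oxo-2H-chromen-7-yl)oxy]acetic acid | OC(=O)COc1ccc2ccc(=O)oc2c1
F3 | step 5 | 7-{[(Z)-2-(tert-butyldimethylsilyloxy)-2-methoxyethenyl]oxy}-2H-chromen-2-one | CO/C(O[Si](C)(C)C(C)(C)C)=C/Oc1ccc2ccc(=O)oc2c1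
F4 | step 8 | 2-oxo-3-[(2-oxo-2H-chromen-7-yl)oxy]-2H-chromene-6,7-diyl diacetate | CC(=O)Oc1cc2oc(=O)c(Oc3ccc4ccc(=O)oc4c3)cc2cc1OC(C)=O
F5 | step 8 | 7-hydroxy-2-oxo-3-[(2-oxo-2H-chromen-7-yl)oxy]-2H-chromen-6-yl acetate | CC(=O)Oc1cc2cc(Oc3ccc4ccc(=O)oc4c3)c(=O)oc2cc1O
F6 | step 8 | 7-methoxy-2-oxo-3-[(2-oxo-2H-chromen-7-yl)oxy]-2H-chromen-6-yl acetate | COc1cc2oc(=O)c(Oc3ccc4ccc(=O)oc4c3)cc2cc1OC(C)=O
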